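**Remark 1 (numbering).** Core locants are used for all bicyclic compounds and for the atoms of their precursors: C1 = methyl-bearing fusion carbon, C2, C3, C4 = ester carbinol, C5 = fusion CH, C6 = CHOH, C7=C8(CH3), C9 = C=O, C10 = CH2; in these locants the target is (1R,4R,5S,6S).

**Remark 2 (assumption on the chemistry).** Rh2(S-PTAD)4, dirhodium tetrakis[(S)-(1-adamantyl)(N-phthalimido)acetate], is taken to induce in the same sense as Rh2(R-DOSP)4 and so to give cyclopropane 9 with C8 (R) and C6 (S); if the sense is the opposite, Rh2(R-PTAD)4 is used and nothing else changes.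

## Structural features

The target is a trans-fused bicyclo[5.3.0]decane: a cyclopentane and a cycloheptenone share the C1–C5 bond, and every substituent sits on or next to that bond. C1 is a quaternary, methyl-bearing carbon common to both rings. C5 (H), C4 (tertiary oxygen and isopropyl) and C6 (secondary hydroxyl) follow it without a gap, so four contiguous stereocentres must be set: C1–CH3 trans to C5–H, C4–O cis to the C1 methyl, C6–OH cis to C5–H. The seven-membered ring holds a 2-methyl enone (C7=C8(CH3)–C9=O) whose γ-carbon is the C6 carbinol, and C10 is a methylene between the ketone and the quaternary C1. Fragile points are the β-oxygenated carbonyl relationships met on the way (C4=O with C6–O; retro-aldol and β-elimination), the tertiary C4 aryl ester 1,3 to a free secondary hydroxyl (acyl shift, ionisation), and the phenol and γ-hydroxy enone (base, oxidants). The real difficulty is twofold: a quaternary stereocentre inside a seven-membered ring, and esterification of the hindered O4 while the more reactive O6 ends free. The key step uses the fact that C8–C9–C10 is a three-carbon unit oxygenated at its central atom and C7–C6–C5–C1 a four-carbon unit whose C5=C1 bond can lie in a cyclopentenone. A 2-siloxyvinyl carbenoid and a 2-vinylcyclopentenone therefore give the cycloheptadiene in a formal [4+3] event that forms C7–C8 and C1–C10 and fixes C1.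

## Logic of the disconnections

22 from 21: the two O–Si bonds (phenol oxygen and O6) are cut last. Silyl groups are needed because O6 must be blocked during acylation of O4 and the phenol must not compete. The gain is one final operation for both. The demand is a non-basic fluoride source, so that the ester does not shift from O4 to O6.

21 from 17 and 20: the O4–C(=O) bond is cut. This is the only convergent bond, and it removes the whole arene. The forward step must acylate a hindered tertiary alkoxide next to an enolisable enone, so O–H deprotonation at low temperature must outrun C–H deprotonation.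

20 from 19 from 18: the C–Cl and O–Si bonds are cut back to the commercial acid. A silyl ester gives the acid chloride under neutral conditions that spare the aryl silyl ether.

17 from 16 from 14 (through 15): no skeletal bond is cut. The C7=C8 bond is traced to an exocyclic C8=CH2, and that to the ester carbon and the C8=C9 enol ether of 14. The ester carbon already sits on C8, so reducing it to the methyl group avoids adding one carbon and expelling another. The forward steps need a hydride that tolerates the tertiary alcohol and silyl ethers, mild acid, and a metal hydride isomerisation into the ring.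

14 from 13: the C4–CH(CH3)2 bond is cut, leaving a C4 ketone. The forward step needs a weakly basic isopropyl nucleophile that attacks syn to C5–H.

13 from 12 from 11 from 10: the O6–Si, C6–O and C5–H bonds are traced to the C5=C6 enone of 10, whose β-carbon is C6. This leads straight back to the key-step product. The demands are attack at C6 anti to the C1 methyl and protonation of C5 to the trans fusion.

10 from 9 from 5 and 8: C1–C10 and C7–C8 are cut (with C6–C8 of the transient cyclopropane). One operation reduces a bicyclic compound with a quaternary stereocentre to two achiral fragments. The forward step must be chemoselective for the vinyl group, cis-selective, enantioselective, and must pass a boat Cope transition state with an inward methyl.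

5 from 3 and 4, 3 from 1: the sp2–sp2 bond C5–C6 and then C5–Br are cut. The forward steps are a cross-coupling on an α-bromoenone and a bromination–dehydrobromination.

8 from 7 from 6: the O–Si bond and the C=N2 unit are removed. The forward steps are diazo transfer to an active methylene and soft enolisation.

## Other disconnections considered

Alternative 1: The cut is C1–CH3 and C5–C6 on 3-allylcyclopent-2-en-1-one A1. A copper-catalysed, ligand-controlled conjugate methylation creates C1, and the metal enolate is intercepted at C5 by but-2-ynal A2 to give aldol A3, which holds C1, C5, C6 and the C4 ketone.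
- In its favour: three of the four stereocentres and all carbons except isopropyl and aroyl are assembled in one flask from achiral, cheap materials with a base-metal catalyst, and C5 is set by C–C bond formation, not by protonation. On these points it is better than the chosen plan, whose key step fixes only C1.
- Against it here: no ring is closed. The seven-membered ring must still be made by joining C8 to C9 after the allyl terminus has lost one carbon, and an endocyclic enone from an alkyne needs a formal anti addition or several redox steps. The enolate faces differ only by methyl against allyl on C1, so the trans relation of C5–H and C1–CH3 is not assured. C6 comes from an open aldol, and five-membered enones are the harder acceptors for enantioselective quaternary-centre formation.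
- Comparison: in structure A3 is richer in stereocentres than 10 but poorer in rings. In mechanism it relies on acyclic stereocontrol where the chosen plan relies on a stereospecific pericyclic shift. In step economy the opening is equal or shorter, but the deferred medium-ring closure is expected to consume that advantage.

Alternative 2: The cut is C5–C6 and C1–C10. The acetoxypyranone ester A4 (from oxidative ring expansion of a furylcarbinol and esterification with an (E)-hydroxy enone) loses acetate under amine base, and the 3-oxidopyrylium adds across the tethered enone to give adduct A5.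
- In its favour: the seven-membered ring arrives with its final C7=C8(CH3)–C9=O enone and with oxygen on C6 (as the ether bridge). The tether and the (E)-alkene translate into the relative configuration of C1, C5 and C6 in one concerted step. In oxidation-state economy around C6–C9 it is clearly better than the chosen plan.
- Against it: the five-membered carbocycle is not formed. The lactone carbon on C10 must be excised, the C10–O bridge cleaved reductively, and C2–C3 closed by enolate alkylation before the isopropyl addition. The dipolarophile is a trisubstituted enone that must form a quaternary centre, and absolute control would rest on hydrogen-bonding co-catalysis best established for simpler partners.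
- Comparison: in structure A5 maps more functional groups but one ring fewer onto the target than 10. In mechanism both make C1–C10 in a pericyclic step (equal in kind), but the chosen plan takes its absolute configuration from a metal catalyst with a broad record. In step economy it needs more steps before (tether assembly) and after (tether excision, ring closure), so the chosen plan is expected to be shorter.

Alternative 3: The cut is C5–C1 and C5–C6. The carbene carbon C5 of diazoketone A6 is inserted into an arene bond by an achiral dirhodium tetracarboxylate, and the norcaradiene opens to the bicyclic trienone A7.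
- In its favour: both rings, the C8 methyl and the C9 oxygen (as enol ether) come from a cheap arene in very few steps. In speed to the bicyclic skeleton it is better than the chosen plan, and the mechanism (metal carbene addition followed by a pericyclic reorganisation) is of the same family, so equal.
- Against it: A7 lacks the C1 methyl, so the quaternary centre must be made later by conjugate addition after double-bond isomerisation. Its only stereocentre is labile, so all four stereocentres and the absolute configuration remain to be set on a polyene prone to hydrogen shifts. The carbene must choose the C1–C6 over the C1–C10 arene bond, C6 must be oxygenated selectively among three double bonds, and the diazoketone usually calls for diazomethane, a hazard the chosen plan avoids.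
- Comparison: the chosen plan delivers the quaternary centre enantioenriched, which A7 does not. The alternative is shorter to the skeleton but longer to the stereotriad, so the chosen plan is judged the safer.

Key step: step 5

## Route

**Step 1**
Reactants: 1 3-methylcyclopent-2-en-1-one
Product: 3 2-bromo-3-methylcyclopent-2-en-1-one, via 2,3-dibromo-3-methylcyclopentan-1-one 2 (not isolated)
Conditions: Br2, CH2Cl2, 0 °C; then Et3N, 0 °C → rt
Reagents that add atoms: bromine (BrBr)
Why: Bromine adds across C5=C1 and Et3N removes the acidic C5–H with loss of the C1 bromide (E1cB), the standard bromination–dehydrobromination route to α-bromoenones; no stereocentre remains.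

**Step 2**
Reactants: 3 2-bromo-3-methylcyclopent-2-en-1-one; 4 potassium vinyltrifluoroborate
Product: 5 2-ethenyl-3-methylcyclopent-2-en-1-one
Conditions: PdCl2(dppf)·CH2Cl2 (3 mol%; dppf = 1,1'-bis(diphenylphosphino)ferrocene), Cs2CO3, THF/H2O 9:1, 80 °C
Reagents that add atoms: none
Why: Suzuki–Miyaura coupling: zerovalent palladium inserts into the C5–Br bond, the hydrolysed trifluoroborate transmetalates and reductive elimination forms C5–C6. Boron replaces tin to keep toxic residues out, and the volatile diene is used at once.

**Step 3**
Reactants: 6 methyl acetoacetate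
Product: 7 methyl 2-diazo-3-oxobutanoate
Conditions: 4-acetamidobenzenesulfonyl azide, Et3N, MeCN, 0 °C → rt
Reagents that add atoms: 4-acetamidobenzenesulfonyl azide (CC(=O)Nc1ccc(cc1)S(=O)(=O)N=[N+]=[N-])
Why: Regitz diazo transfer to the doubly activated methylene; this sulfonyl azide is chosen as the less shock-sensitive transfer reagent.

**Step 4**
Reactants: 7 methyl 2-diazo-3-oxobutanoate
Product: 8 methyl 3-[(tert-butyldimethylsilyl)oxy]-2-diazobut-3-enoate
Conditions: TBSOTf, Et3N, CH2Cl2, 0 °C
Reagents that add atoms: tert-butyldimethylsilyl trifluoromethanesulfonate (CC(C)(C)[Si](C)(C)OS(=O)(=O)C(F)(F)F)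
Why: Soft enolisation of the acetyl group and O-silylation give the 2-siloxyvinyl diazoacetate without touching the diazo ester. The TBS group is chosen because this enol ether must mask C9 through six later steps; 8 is kept cold and used without distillation.

**Step 5**
Reactants: 5 2-ethenyl-3-methylcyclopent-2-en-1-one; 8 methyl 3-[(tert-butyldimethylsilyl)oxy]-2-diazobut-3-enoate
Product: 10 (1R)-bicyclic dienone (C4 ketone conjugated to C5=C6; methyl ester on C8; C8=C9 TBS enol ether; C1 methyl), via cis-divinylcyclopropane 9 (not isolated)
Conditions: Rh2(S-PTAD)4 (1 mol%), hexanes, −20 °C → rt, slow addition of 8 (1.5 equiv); then toluene, 110 °C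
Reagents that add atoms: none
Why: The dirhodium tetracarboxylate converts 8 into a donor/acceptor (2-siloxyvinyl)(methoxycarbonyl) carbenoid, which adds in a concerted, asynchronous way to the monosubstituted C6=C7 bond of 5 and gives cyclopropane 9 (bonds C8–C7 and C8–C6) with the siloxyvinyl group cis to the cyclopentenyl group. The closest known reaction type is the tandem dirhodium-catalysed cyclopropanation/Cope rearrangement of siloxyvinyldiazoacetates with dienes (formal [4+3] cycloaddition), including 1-vinylcycloalkenes that deliver ring-fusion quaternary centres. On warming, 9 undergoes a [3,3]-sigmatropic shift through the boat transition state: C6–C8 breaks, C10–C1 forms and the double bonds move to C8=C9 and C5=C6. The three-membered ring closes by [2+1] carbene addition and is consumed again; the seven-membered ring closes by this suprafacial pericyclic shift, not by an ionic exo or endo cyclisation, so only the cis,cis-1,4-diene can form. C1 is the only stereocentre that survives: the shift is stereospecific, so C1 (R) follows from the configuration of 9, which the chiral carboxylate ligands impose by face selection at the carbenoid. The step needs chemoselectivity for the vinyl group over the tetrasubstituted, carbonyl-conjugated C5=C1 bond and over the ketone oxygen (secured by the preference of donor/acceptor carbenoids for terminal alkenes) and cis diastereoselectivity (inherent to such carbenoids). The adamantylglycinate ligand is chosen over a prolinate because it is regarded as the better match for 2-siloxy-substituted vinylcarbenoids. Heating is needed because the C1 methyl is Z to the cyclopropane and must point inward in the boat; release of ring strain and formation of the conjugated enone drive the step.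

**Step 6**
Reactants: 10 (1R)-bicyclic dienone
Product: 11 (1R,5R,6S)-5,6-epoxy ketone (oxirane oxygen on the face opposite the C1 methyl; C4 ketone; ester and enol ether unchanged)
Conditions: t-BuOOH (anhydrous, in decane), DBU, CH2Cl2, 0 °C → rt
Reagents that add atoms: tert-butyl hydroperoxide (CC(C)(C)OO)
Why: Weitz–Scheffer nucleophilic epoxidation: the peroxide anion adds to the enone β-carbon C6 and the enolate closes on O–O, while the push-pull C8=C9 enol ether is not an acceptor for a nucleophilic oxidant. Addition is expected on the C6 face away from the pseudoaxial C1 methyl, which sets C6 (S).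

**Step 7**
Reactants: 11 (1R,5R,6S)-5,6-epoxy ketone
Product: 12 (1R,5S,6S)-β-hydroxy ketone (C4 ketone; C5–H and C6–OH both on the face opposite the C1 methyl; trans ring fusion)
Conditions: SmI2 (2.5 equiv), THF/MeOH, −78 °C
Reagents that add atoms: none
Why: Reductive opening of an α,β-epoxy ketone: two single-electron transfers cleave only the C5–O bond, so C6 keeps its configuration. Methanol should protonate the trivalent samarium enolate at C5 on the face anti to the axial C1 methyl (the face that carries the C6 oxygen), giving the trans fusion; −78 °C suppresses β-elimination.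

**Step 8**
Reactants: 12 (1R,5S,6S)-β-hydroxy ketone
Product: 13 (1R,5S,6S)-C6 TBS ether of 12
Conditions: TBSOTf, 2,6-lutidine, CH2Cl2, −78 °C
Reagents that add atoms: tert-butyldimethylsilyl trifluoromethanesulfonate (CC(C)(C)[Si](C)(C)OS(=O)(=O)C(F)(F)F)
Why: Silylation of a secondary aldol-type hydroxyl under non-enolising conditions; it blocks retro-aldol cleavage now and reserves O6 during the later acylation of O4.

**Step 9**
Reactants: 13 (1R,5S,6S)-C6 TBS ether
Product: 14 (1R,4R,5S,6S)-tertiary alcohol (C4–OH cis to the C1 methyl; C4 isopropyl cis to C5–H)
Conditions: i-PrMgCl, CeCl3 (anhydrous), THF, −78 → −20 °C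
Reagents that add atoms: isopropylmagnesium chloride (CC(C)[Mg]Cl)
Why: Organocerium 1,2-addition to a hindered, enolisable ketone; the low basicity suppresses enolisation, β-elimination and β-hydride reduction, and the vinylogous carbonate ester is inert at this temperature. Attack on the C4 face syn to C5–H, anti to the pseudoaxial C1 methyl and to the C5–C6 bond, should set C4 (R).

**Step 10**
Reactants: 14 (1R,4R,5S,6S)-tertiary alcohol
Product: 16 (1R,4R,5S,6S)-α-methylene ketone (C8=CH2; C9 ketone; C4–OH; C6–OTBS), via 2-siloxyallyl alcohol 15 (not isolated)
Conditions: i-Bu2AlH (5 equiv), CH2Cl2, −78 → −20 °C; then 1 M HCl, THF, 0 °C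
Reagents that add atoms: none
Why: 1,2-Reduction of the β-siloxy acrylate gives allylic alcohol 15; acid ionises its C–O bond with help from the enol ether oxygen, and loss of the silyl group gives the exocyclic enone (Stork–Danheiser-type reductive transposition). The ester carbon thus becomes the future C8 methyl carbon and no stereocentre is touched.

**Step 11**
Reactants: 16 (1R,4R,5S,6S)-α-methylene ketone
Product: 17 (1R,4R,5S,6S)-enone alcohol (C7=C8(CH3)–C9=O; C4–OH free; C6–OTBS)
Conditions: RhCl3·3H2O (5 mol%), EtOH, 75 °C
Reagents that add atoms: none
Why: Rhodium hydride addition and β-hydride elimination move the exocyclic double bond into the ring, a known isomerisation of α-methylene ketones to the more stable trisubstituted endocyclic enone. C6 is not affected because the conjugated C7=C8 enone is the thermodynamic sink.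

**Step 12**
Reactants: 18 4-hydroxybenzoic acid
Product: 19 tert-butyldimethylsilyl 4-[(tert-butyldimethylsilyl)oxy]benzoate
Conditions: TBSCl (2.2 equiv), imidazole, DMF, rt
Reagents that add atoms: tert-butyldimethylsilyl chloride (CC(C)(C)[Si](C)(C)Cl)
Why: Imidazole-promoted silylation of both the phenol and the acid.

**Step 13**
Reactants: 19 tert-butyldimethylsilyl 4-[(tert-butyldimethylsilyl)oxy]benzoate
Product: 20 4-[(tert-butyldimethylsilyl)oxy]benzoyl chloride
Conditions: (COCl)2, DMF (cat.), CH2Cl2, 0 °C → rt
Reagents that add atoms: oxalyl chloride (ClC(=O)C(Cl)=O)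
Why: The silyl ester is converted by the chloroiminium species into the acid chloride with loss of TBSCl, CO and CO2; no HCl is formed, so the aryl silyl ether survives.

**Step 14**
Reactants: 17 (1R,4R,5S,6S)-enone alcohol; 20 4-[(tert-butyldimethylsilyl)oxy]benzoyl chloride
Product: 21 (1R,4R,5S,6S)-bis-silyl ester (O4 4-(TBSO)benzoate; C6–OTBS; enone as in 17)
Conditions: LiN(SiMe3)2 (1.05 equiv), THF, −78 °C; then 20 (1.5 equiv), −78 → 0 °C
Reagents that add atoms: none
Why: O–H deprotonation is much faster than C–H deprotonation of the enone, and the lithium tertiary alkoxide is acylated by the aroyl chloride, the usual way to esterify hindered tertiary alcohols. The silyl ether on O6 leaves O4 as the only oxygen nucleophile.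

**Step 15**
Reactants: 21 (1R,4R,5S,6S)-bis-silyl ester
Product: 22 target, (1R,4R,5S,6S)-6-hydroxy-4-isopropyl-1,8-dimethyl-9-oxobicyclo[5.3.0]dec-7-en-4-yl 4-hydroxybenzoate (core locants)
Conditions: HF·pyridine, pyridine, THF, 0 °C → rt
Reagents that add atoms: none
Why: Fluoride cleaves the aryl and the secondary Si–O bonds in one operation; the buffered, weakly acidic medium avoids the 1,3-acyl shift from O4 to O6 and ionisation of the tertiary ester.

## Compound list

1 | 3-methylcyclopent-2-en-1-one | CC1=CC(=O)CC1 | starting material
2 | 2,3-dibromo-3-methylcyclopentan-1-one (racemic, bromines trans) | CC1(Br)CCC(=O)C1Br | intermediate (not isolated)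
3 | 2-bromo-3-methylcyclopent-2-en-1-one | CC1=C(Br)C(=O)CC1 | intermediate
4 | potassium vinyltrifluoroborate | [K+].F[B-](F)(F)C=C | starting material
5 | 2-ethenyl-3-methylcyclopent-2-en-1-one | CC1=C(C=C)C(=O)CC1 | intermediate
6 | methyl acetoacetate | COC(=O)CC(C)=O | starting material
7 | methyl 2-diazo-3-oxobutanoate | COC(=O)C(=[N+]=[N-])C(C)=O | intermediate
8 | methyl 3-[(tert-butyldimethylsilyl)oxy]-2-diazobut-3-enoate | COC(=O)C(=[N+]=[N-])C(=C)O[Si](C)(C)C(C)(C)C | intermediate
9 | methyl (1R,2S)-1-{1-[(tert-butyldimethylsilyl)oxy]ethenyl}-2-(2-methyl-5-oxocyclopent-1-en-1-yl)cyclopropane-1-carboxylate (cyclopropane C1 = core C8, C2 = core C6) | COC(=O)[C@]1(C(=C)O[Si](C)(C)C(C)(C)C)C[C@H]1C2=C(C)CCC2=O | intermediate (not isolated)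
10 | (1R)-bicyclic dienone: C1 methyl, C4 ketone, C5=C6, C8 methyl ester, C8=C9 TBS enol ether | COC(=O)C1=C(O[Si](C)(C)C(C)(C)C)C[C@@]2(C)CCC(=O)C2=CC1 | intermediate
11 | (1R,5R,6S)-5,6-epoxy ketone, oxirane anti to the C1 methyl | COC(=O)C1=C(O[Si](C)(C)C(C)(C)C)C[C@@]2(C)CCC(=O)[C@]2(O3)[C@@H]3C1 | intermediate
12 | (1R,5S,6S)-β-hydroxy ketone, trans-fused, C6–OH free | COC(=O)C1=C(O[Si](C)(C)C(C)(C)C)C[C@@]2(C)CCC(=O)[C@@H]2[C@@H](O)C1 | intermediate
13 | (1R,5S,6S)-C6 TBS ether of 12 | COC(=O)C1=C(O[Si](C)(C)C(C)(C)C)C[C@@]2(C)CCC(=O)[C@@H]2[C@@H](O[Si](C)(C)C(C)(C)C)C1 | intermediate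
14 | (1R,4R,5S,6S)-tertiary alcohol: C4–OH, C4 isopropyl, C6–OTBS, C8 ester, C9 enol ether | COC(=O)C1=C(O[Si](C)(C)C(C)(C)C)C[C@@]2(C)CC[C@@](O)(C(C)C)[C@@H]2[C@@H](O[Si](C)(C)C(C)(C)C)C1 | intermediate
15 | (1R,4R,5S,6S)-2-siloxyallyl alcohol: C8–CH2OH on the C8=C9 TBS enol ether | OCC1=C(O[Si](C)(C)C(C)(C)C)C[C@@]2(C)CC[C@@](O)(C(C)C)[C@@H]2[C@@H](O[Si](C)(C)C(C)(C)C)C1 | intermediate (not isolated)
16 | (1R,4R,5S,6S)-α-methylene ketone: C8=CH2, C9=O | C=C1C(=O)C[C@@]2(C)CC[C@@](O)(C(C)C)[C@@H]2[C@@H](O[Si](C)(C)C(C)(C)C)C1 | intermediate
17 | (1R,4R,5S,6S)-enone alcohol: C7=C8(CH3)–C9=O, C4–OH, C6–OTBS | CC1=C[C@H](O[Si](C)(C)C(C)(C)C)[C@@H]2[C@](C)(CC[C@@]2(O)C(C)C)CC1=O | intermediate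
18 | 4-hydroxybenzoic acid | OC(=O)c1ccc(O)cc1 | starting material
19 | tert-butyldimethylsilyl 4-[(tert-butyldimethylsilyl)oxy]benzoate | CC(C)(C)[Si](C)(C)OC(=O)c1ccc(O[Si](C)(C)C(C)(C)C)cc1 | intermediate
20 | 4-[(tert-butyldimethylsilyl)oxy]benzoyl chloride | CC(C)(C)[Si](C)(C)Oc1ccc(cc1)C(Cl)=O | intermediate
21 | (1R,4R,5S,6S)-bis-silyl ester: O4 4-(TBSO)benzoate, C6–OTBS | CC1=C[C@H](O[Si](C)(C)C(C)(C)C)[C@@H]2[C@](C)(CC[C@@]2(OC(=O)c3ccc(O[Si](C)(C)C(C)(C)C)cc3)C(C)C)CC1=O | intermediate
22 | target, (1R,4R,5S,6S) in core locants | CC1=C[C@H](O)[C@@H]2[C@](C)(CC[C@@]2(OC(=O)c2ccc(O)cc2)C(C)C)CC1=O | target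

## Step count and least certain steps

Total: 15 steps. Longest linear sequence: 11 steps (1 → 3 → 5 → 10 → 11 → 12 → 13 → 14 → 16 → 17 → 21 → 22).

**Step 5 (key step).** Carbene transfer to the twisted, electron-poor vinyl group of 5 may be outrun by capture of the carbenoid at the ketone oxygen or by unproductive diazo decomposition, and enantioselection on this new diene class may be eroded. The fallback removes the carbonyl from the diene; it sets out from 5 and returns at 10. Treatment of 5 with 1,2-bis(trimethylsilyloxy)ethane and catalytic TMSOTf (CH2Cl2, −78 °C, conditions that should not move the double bond) would give 7-methyl-6-vinyl-1,4-dioxaspiro[4.4]non-6-ene F1. This electron-richer diene would be taken through the same dirhodium-catalysed cyclopropanation and Cope shift with 8 to the (1R)-C4 ethylene ketal of 10 F2, and mild hydrolysis of the allylic ketal (pyridinium tosylate, wet acetone) would return 10.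

**Step 6.** Facial selection of peroxide addition at C6 may be poor, because the two faces of the planar enone differ only by C1–CH3 against C1–C10; the base may also remove a C7 proton and move the double bond. The fallback replaces substrate control by a directing hydroxyl; it sets out from 10 and returns at 11. Corey–Bakshi–Shibata reduction with the (S)-oxazaborolidine and BH3·SMe2 would give the (1R,4R)-allylic alcohol with C4–OH on the face opposite the C1 methyl F3. VO(acac)2 and t-BuOOH would deliver the oxirane to the hydroxyl face, giving the (1R,4R,5S,6S)-epoxy alcohol F4, and Parikh–Doering oxidation (SO3·pyridine, DMSO, i-Pr2NEt) would give 11.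

**Step 7.** Protonation of the samarium enolate may occur on the wrong face of C5 (cis fusion), and the C6 alkoxide may be lost by β-elimination back to 10. The fallback sets C5–H and C6–O together by a stereospecific syn addition; it sets out from 10 and returns at 13. Corey–Bakshi–Shibata reduction with the (R)-oxazaborolidine would give the (1R,4S)-allylic alcohol with C4–OH on the face of the C1 methyl F5, and TESOTf with 2,6-lutidine its triethylsilyl ether F6. BH3·THF, then NaBO3·4H2O, should add H to C5 and OH to C6 from the face anti to the silyloxy group, giving the (1R,4S,5S,6S)-C6 alcohol F7. TBSOTf would give the C6 TBS ether F8, pyridinium tosylate in MeOH would free the C4 alcohol F9, and Parikh–Doering oxidation would give 13.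

**Step 9.** The branched reagent may enolise the ketone (followed by loss of the C6 silyloxy group), reduce it by β-hydride transfer, or attack the wrong face. The fallback uses an sp2 nucleophile and a later reduction; it sets out from 13 and returns at 14. CH2=C(CH3)MgBr with CeCl3 (THF, −78 °C) would give the (1R,4S,5S,6S)-isopropenyl carbinol with the same spatial arrangement at C4 F10, and hydrogenation of its 1,1-disubstituted alkene (H2, RhCl(PPh3)3, benzene), which should spare the tetrasubstituted enol ether, would give 14.

**Step 14.** The amide base or the hindered alkoxide may deprotonate the enone (C10–H or C6–H) before acylation occurs, or the alkoxide may be too hindered to acylate at low temperature. The fallback acylates before the ketone exists; it sets out from 15 (isolated after a neutral work-up of step 10 with aqueous potassium sodium tartrate) and returns at 21. The dilithium alkoxide of 15 (n-BuLi, 2.1 equiv, THF, −78 °C) and 20 (2.5 equiv) would give the bis[4-(TBSO)benzoate] of 15 F11. Dilute HCl in THF, then DBU, would hydrolyse the now unstabilised enol ether and expel the primary aroyloxy group (E1cB) to give the α-methylene ketone O4 4-(TBSO)benzoate F12. The isomerisation of step 11 (RhCl3·3H2O, EtOH) would then give 21.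

## Further compounds

F1 | step 5 | 7-methyl-6-vinyl-1,4-dioxaspiro[4.4]non-6-ene | CC1=C(C=C)C2(CC1)OCCO2
F2 | step 5 | (1R)-C4 ethylene ketal of 10 | COC(=O)C1=C(O[Si](C)(C)C(C)(C)C)C[C@@]2(C)CCC3(OCCO3)C2=CC1
F3 | step 6 | (1R,4R)-allylic alcohol from 10, C4–OH anti to the C1 methyl | COC(=O)C1=C(O[Si](C)(C)C(C)(C)C)C[C@@]2(C)CC[C@@H](O)C2=CC1
F4 | step 6 | (1R,4R,5S,6S)-5,6-epoxy C4 alcohol, oxirane syn to C4–OH | COC(=O)C1=C(O[Si](C)(C)C(C)(C)C)C[C@@]2(C)CC[C@@H](O)[C@]2(O3)[C@@H]3C1
F5 | step 7 | (1R,4S)-allylic alcohol from 10, C4–OH syn to the C1 methyl | COC(=O)C1=C(O[Si](C)(C)C(C)(C)C)C[C@@]2(C)CC[C@H](O)C2=CC1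
F6 | step 7 | triethylsilyl ether of F5 | COC(=O)C1=C(O[Si](C)(C)C(C)(C)C)C[C@@]2(C)CC[C@H](O[Si](CC)(CC)CC)C2=CC1
F7 | step 7 | (1R,4S,5S,6S)-C6 alcohol, C4–OTES | COC(=O)C1=C(O[Si](C)(C)C(C)(C)C)C[C@@]2(C)CC[C@H](O[Si](CC)(CC)CC)[C@@H]2[C@@H](O)C1
F8 | step 7 | C6 TBS ether of F7 | COC(=O)C1=C(O[Si](C)(C)C(C)(C)C)C[C@@]2(C)CC[C@H](O[Si](CC)(CC)CC)[C@@H]2[C@@H](O[Si](C)(C)C(C)(C)C)C1
F9 | step 7 | (1R,4S,5R,6S)-C4 alcohol, C6–OTBS | COC(=O)C1=C(O[Si](C)(C)C(C)(C)C)C[C@@]2(C)CC[C@H](O)[C@@H]2[C@@H](O[Si](C)(C)C(C)(C)C)C1
F10 | step 9 | (1R,4S,5S,6S)-isopropenyl carbinol | COC(=O)C1=C(O[Si](C)(C)C(C)(C)C)C[C@@]2(C)CC[C@@](O)(C(C)=C)[C@@H]2[C@@H](O[Si](C)(C)C(C)(C)C)C1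
F11 | step 14 | bis[4-(TBSO)benzoate] of 15 (primary allylic and tertiary O4 esters) | CC(C)(C)[Si](C)(C)Oc1ccc(cc1)C(=O)OCC1=C(O[Si](C)(C)C(C)(C)C)C[C@@]2(C)CC[C@@](OC(=O)c3ccc(O[Si](C)(C)C(C)(C)C)cc3)(C(C)C)[C@@H]2[C@@H](O[Si](C)(C)C(C)(C)C)C1
F12 | step 14 | α-methylene ketone O4 4-(TBSO)benzoate, C6–OTBS | C=C1C(=O)C[C@@]2(C)CC[C@@](OC(=O)c3ccc(O[Si](C)(C)C(C)(C)C)cc3)(C(C)C)[C@@H]2[C@@H](O[Si](C)(C)C(C)(C)C)C1
A1 | alternative 1 | 3-allylcyclopent-2-en-1-one | C=CCC1=CC(=O)CC1
A2 | alternative 1 | but-2-ynal | CC#CC=O
A3 | alternative 1 | (2S,3R)-3-allyl-2-[(1R)-1-hydroxybut-2-yn-1-yl]-3-methylcyclopentan-1-one | CC#C[C@H](O)[C@@H]1[C@](C)(CCC1=O)CC=C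
A4 | alternative 2 | (E)-2-methyl-4-oxopent-2-en-1-yl 6-acetoxy-4-methyl-3-oxo-3,6-dihydro-2H-pyran-2-carboxylate (mixture of diastereomers) | CC1=CC(OC(C)=O)OC(C(=O)OC/C(C)=C/C(C)=O)C1=O
A5 | alternative 2 | oxygen-bridged cycloheptenone adduct with C10–C2 lactone and C5 acetyl group | CC1=C[C@H]2[C@@H](C(C)=O)[C@]3(C)COC(=O)[C@@]3(O2)C1=O
A6 | alternative 3 | 1-diazo-4-(3-methoxy-4-methylphenyl)butan-2-one | COc1cc(CCC(=O)C=[N+]=[N-])ccc1C
A7 | alternative 3 | (8aR)-5-methoxy-6-methyl-3,8a-dihydroazulen-1(2H)-one | COC1=C(C)C=C[C@H]2C(=O)CCC2=C1
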